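Readings and results come from a simulation on assumed constants, and the scatter is random.

At 30 min I want to know where the D of this flask has gone, so I follow one molecule.

| flask | D | Q | remark | time |
|---|---|---|---|---|
| eta | 0.40 M | 7.7 mol% | the very flask that is asked about, followed so far |  |
| theta | 0.20 M | 7.7 mol% | run made earlier |  |
| flask | 0.40 M | 7.7 mol% |  | 30 min |

| run | time / min | Z / % | D / % |
|---|---|---|---|
| eta | 0.417 | 0.8 | 86.5 |
| eta | 1.33 | 5.8 | 65.8 |
| eta | 2.00 | 12.2 | 56.3 |
| eta | 3.00 | 22.4 | 42.2 |
| eta | 5.00 | 41.8 | 19.3 |
| eta | 6.00 | 51.9 | 8.3 |
| theta | 2.00 | 13.3 | 16.5 |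
| theta | 4.00 | 33.7 | 0 |
| theta | 6.00 | 48.0 | 0.4 |
| theta | 8.00 | 58.9 | 0.2 |
| theta | 10.0 | 65.7 | 0.3 |
| theta | 12.0 | 70.5 | 0.6 |

(each reading ± 0.5 percentage points)

- solid, in amounts per volume of the solution: D
- the analysis behind the earlier runs scatters by 0.5 percentage points, standard deviation
- on the list of suspects stand: G -> E; D <-> G; G + Q -> Q + Z
- at the start none of D is in solution

- how much Z there is at 30 min, in percent of the D charged
- the change that raises the amount of Z at 30 min, in percent of the D charged most ("none" if none brings more than 2 percentage points) (Monday's / Thursday's / Sunday's / none)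
- amount of Z at 30 min, in percent of the D charged, after Sunday's

- Monday's: doubling the solubility of D, all else as stated
- Thursday's: doubling the dissolution coefficient of D, all else as stated
- Sunday's: doubling the amount of Q, all else as stated

1. I take it that a molecule of D dissolves to G, and G then meets a fork: with Q it goes to Z, or alone to E. If both routes are first order in G, then at a given c_Q the chance of reaching Z doesn't depend on how much G stands in solution.

2. In the theta run D reads 0 % at 4.00 min. After that the steps in Z shrink by a factor of 0.695 per reading, which reads as a decay of G at about 0.182 min⁻¹. Summing the remaining steps, Z in the theta run ends near 81.4 %, so the odds there are 4.39.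

3. This flask, the eta run, has twice the c_Q of the theta run. I take the route to Z to go with c_Q, so S reads about 8.77. S is the rate of G to Z divided by the rate of G to E, a selectivity factor.

4. The chance of Z is S/(1+S), which is 89.8 %. Sunday's doubles S and gives 94.6 %, a gain of 4.8 percentage points. Monday's and Thursday's touch the solid and leave c_Q as it is, so S stays.

5. Is one number enough? It is if the fork is finished in time. The solid in this flask lasts to about 6.69 min. G then decays at 0.330 min⁻¹, which leaves 0.0456 % of that G at the asked time. So in this flask I read the outcome off S.

The forecast gives 90 %, Sunday's as the best change, and 94.6 % after it, holding that “yield is just selectivity”.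

The flask gives 89.1 %. The best change is Sunday's, with 94.3 %, a gain of 5.1 points, against 0.0057 points for Monday's and 0 points for Thursday's.

    G → E (k = 6.20 × 10⁻⁴ s⁻¹)
    D ⇌ G, rate k2*(cs2 - [G]) while solid is left; crystals form when [G] > cs2 (solubility = 0.190 M, k = 0.0136 s⁻¹)
    G + Q → Q + Z (k = 0.165 M⁻¹ s⁻¹)

In this flask the half-life of G by the step to Z is 2.3 min, against 18.6 min by the step to E, and Z stands to E at 8.20, where my S, read off the theta readings, gave 8.77. S carries no clock, but that didn't count here: G is down to 0.0115 % at 30.0 min, and at 300 min Z still stands at 89.1 %. A neighbour flask with 0.68 M of D at the same loading has S of about 14.9, a chance of 93.7 %; it gives 93.3 %.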